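**The constants.** The constants 7.5 L² mol⁻² min⁻¹ and 2.4 L² mol⁻² min⁻¹ say that left-handed substrate is consumed faster, a selectivity factor of 3.12, while the racemization catalyst keeps refilling it from right-handed substrate.

left-handed substrate 0.40 M; solid reagent 0.880 M; free catalyst 56 mM; racemization catalyst 14 mM; right-handed substrate 0.40 M; time 15 h

* left-handed product at 15 h, in percent of the left-handed substrate and right-handed substrate together charged
* right-handed product at 15 h, in percent of the left-handed substrate and right-handed substrate together charged

**Enough partner.** This flask holds 0.880 M of solid reagent against 0.800 M of substrate, so I expect a surplus of 0.0800 M partner. On that surplus the last substrate has a half-life near 31.3 min, far shorter than the run, so I count on full conversion and need only the split.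

**Partner level.** For the early part I let dissolution balance use, with both substrates still taken at their charge, which gives [partner] near 0.184 M.

**The lag.** At that level, the pseudo-first-order consumption rates of the two substrates differ by 0.0526 min⁻¹, and racemization runs at 0.364 min⁻¹, which is faster. A small difference between the substrates is therefore held steady. Racemization feeds one form and drains the other, so the lag, the fraction by which [left-handed substrate] stands below [right-handed substrate], is the gap over two times the racemization rate: 7.22%.

**My number.** The product ratio is then the selectivity factor times one minus the lag, so left-handed product takes 74.4% of the product.

**Weak link.** The weak link is the constant [partner]. After the first minutes it lies between the surplus and the solubility 0.33 M. Putting those two ends through the same rule gives 75.2% and 73.1%, and my number stands between them.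

**The result.** The forecast gives 74.2% and 25.8%, saying “so this is a dynamic kinetic resolution”; the simulated flask gives 74.4% and 25.6%.

    solid reagent ⇌ partner, rate k1*(cs1 - [partner]) while solid is left; crystals form when [partner] > cs1 (cs1 = 0.33 M, k1 = 0.28 min⁻¹)
    partner + free catalyst + left-handed substrate → free catalyst + left-handed product (k2 = 7.5 L² mol⁻² min⁻¹)
    left-handed substrate + racemization catalyst ⇌ right-handed substrate + racemization catalyst, rate k3*[racemization catalyst]*[left-handed substrate] forward; the back reaction follows from the equilibrium constant (k3 = 26 L mol⁻¹ min⁻¹)
    partner + free catalyst + right-handed substrate → free catalyst + right-handed product (k4 = 2.4 L² mol⁻² min⁻¹)

**Rates compared.** In this flask at 0.145 h, left-handed substrate has a half-life of 1.9 min by the forward racemization rate and 0.14 h by its turning into left-handed product, the first shorter by a factor of 4.30. The lag read from the two products of this flask, an average over its run, is 7.12%. The neighbour flask with 0.53 M of solid reagent ends at 0 M partner, so my share times its partner per substrate gives 49.3%, and its left-handed product stands at 49.5%.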